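If each impurity takes one catalyst out of the round, treat the poisoning as a titration and freeze what it leaves.

| setting | teal | green | flask |
|---|---|---|---|
| substrate | 1 M | 1 M | 1.0 M |
| precatalyst | 1 mM | 1 mM | 1.0 mM |
| impurity | 0.20 mM | 0.31 mM | 0.41 mM |
| remark | run made earlier | run made earlier |  |
| time |  |  | 2.5 h |

| run | time / min | isomer of the product / % | target / % | substrate / % |
|---|---|---|---|---|
| teal | 8.00 | 8.7 | 44.9 | 48.9 |
| teal | 15.0 | 12.6 | 49.0 | 42.3 |
| teal | 25.0 | 15.3 | 43.5 | 39.1 |
| teal | 50.0 | 18.9 | 41.2 | 40.1 |
| teal | 90.0 | 20.1 | 41.5 | 37.4 |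
| green | 20.0 | 14.2 | 45.2 | 39.6 |
| green | 40.0 | 17.2 | 42.8 | 37.0 |
| green | 50.0 | 19.4 | 43.2 | 38.7 |
| green | 80.0 | 22.5 | 42.4 | 37.9 |
| green | 90.0 | 21.3 | 41.1 | 37.7 |

(standard deviation of a reading: 1 percentage point)

- share of isomer of the product in isomer of the product plus target at 40 s
- share of isomer of the product in isomer of the product plus target at 2.5 h
- which of isomer of the product and target there is more of at 2.5 h

In the flask the working fraction is 59.0 %, the part of the catalyst charge left after that titration; the teal run has 80.0 % and the green run 69.0 %. Apply the bench rule: while a working fraction stands, read the end of the run from its plateau. At 90.0 min the isomer share reads 32.6 % in the teal run and 34.1 % in the green run, so commit to the mean of these readings, 33.4 %, for the flask at 2.5 h, with target ahead. Stretch the green time by the ratio of working fractions: 90.0 min becomes 1.75 h, which is shorter than 2.5 h.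

Find the borders by ratios. Impurity over precatalyst is 0.410 in the flask, and the rule stops where this ratio reaches 1; below that, the impurity is the limiting reagent of the poisoning. The rule also stops in time: 40 s is 0.0833 of the time of the first teal reading, where the share reads 16.2 %, so take no early figure from a plateau.

The forecast gave 10 %, 34 % and target ahead, holding that “Matching plateaus suggest equilibrium rather than catalyst death”. The flask gives 36.5 % at 40 s and 33.8 % at 2.5 h, with target at 41.3 % and isomer of the product at 21.0 %.

    substrate + free catalyst ⇌ target + free catalyst, rate k1*[substrate]*[free catalyst] forward; the back reaction follows from the equilibrium constant (K = 1.10, k = 4.80 L mol⁻¹ s⁻¹)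
    target ⇌ isomer of the product (K = 0.510, k = 1.40 × 10⁻⁴ s⁻¹)
    isomer of the product ⇌ substrate (k = 4.40 × 10⁻⁴ s⁻¹)
    substrate → decomposition product (k = 4.80 × 10⁻⁷ s⁻¹)
    precatalyst → free catalyst (k = 0.00510 s⁻¹)
    free catalyst + impurity → spent catalyst (k = 12.0 L mol⁻¹ s⁻¹)

Set the working fraction of 59.0 % beside the flask at 2.50 h: free catalyst stands at 59.0 % of the catalyst charge, spent catalyst at 41.0 %, precatalyst at 0 %, and impurity at 0 % of its own charge. Now reckon the neighbour flask charged with 0.0016 M of impurity, precatalyst held. Its ratio is 1.60, past the border, and the titration leaves 37.5 % of the impurity charge. That neighbour flask ends with 37.5 % of its impurity, free catalyst at 0 % and spent catalyst at 100 %. At the end its isomer share is 37.1 %, and its substrate, 41.4 %, stands above its target, 36.7 %.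

(The earlier runs and the new flask were computed for substances that don't exist.)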